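## Analysis of the target

Locants used throughout: ring A is the six-membered carbocycle, with C1 (C=O), C2 (allyl-bearing), C3 (H), C4 (sp3, bears OCH3 and the side chain), C5 (bears OCH3) and C6 (H). The side chain is C8 (bonded to C4, bears the methyl C9) doubly bonded to C7 (H, bonded to ring B, the 3,4-dimethoxyphenyl ring).

- The target is a monocyclic, cross-conjugated cyclohexa-2,5-dienone (ring A) joined to ring B through a trisubstituted propenyl bridge.
- The only stereocenter is C4, of (S) configuration. It is fully substituted and doubly allylic, bears OCH3 and C8, and lies between the sp2 carbons C3 and C5, so it can be neither epimerised nor corrected once made.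
- The second stereo-element is the (E) geometry of C7=C8, with ring A trans to ring B.
- Ring A is a resorcinol at the oxidation level "phenol plus two electrons": O on C1 and O on C5 are the 1,3-oxygens of a resorcinol.
- The feature the strategy uses is that O on C4 and O on C5 of ring A are vicinal, on an sp3/sp2 carbon pair. A two-atom bridge can span them in a six-membered ring.
- Sensitive groups are:
  - the p-quinol ether at C4 (acid-induced dienone–phenol rearrangement or aromatisation with loss of the C4 oxygen; ionisation by zerovalent palladium);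
  - the vinylogous ester C5–OCH3/C1=O (exchange, hydrolysis);
  - the terminal allyl group (migration into conjugation);
  - the electron-rich styrene (oxidants, acid).
- The synthesis is hard because any flat precursor of ring A (arene, quinone) has two enantiotopic faces at C4 that differ only through remote substituents. In addition, an electrophilic ring A is conjugated with the side chain, so C7 competes with C4 for any oxygen nucleophile.

## Retrosynthetic reasoning

**18 from 17.** The O–CH3 bond on the C4 oxygen is cut last. The C4–O bond is not touched, so the forward O-methylation of tertiary alcohol 17 cannot affect the stereocenter.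

**17 from 15.** The two methoxy-type oxygens on C4 and C5 are tied back into a temporary ring, the 1,4-dioxan-2-one of 15. It joins O on C4 (as the acyloxy oxygen) and O on C5 (as the enol-ether oxygen) through a lactic acid unit. This ring is not in the target. Forward, one methanolysis operation must open the lactone and exchange the lactate ether on C5 for methoxide, releasing the auxiliary.

**15 from 12 (key disconnection).** The C4–O bond is cut and ring A is re-aromatised, giving phenol 12: a resorcinol whose oxygen next to the side chain carries a lactic dimethylamide. This is the place to cut because it removes the only stereocenter and the dienone in one stroke, leaving a flat arene with every carbon in place. Forward, a trivalent iodine oxidant makes C4 electrophilic and the amide oxygen of the tether is delivered to it. The six-membered closure forces the oxygen onto C4 rather than C7, and the stereocenter of the tether chooses the face.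

**12 from 10.** The C2–allyl bond is cut by a retro-Claisen rearrangement to aryl allyl ether 10. The same allyl group thus protects the phenol through the earlier steps and then becomes the C-allyl group without a new reagent. Forward, the [3,3] shift must go to the ortho position remote from the lactamide ether.

**10 from 9 from 7.** The C8–C9 bond is cut: the methyl group comes from cross-coupling of enol triflate 9, made from benzyl ketone 7. This is chosen over an olefination because the enolate geometry of an aryl benzyl ketone is reliably Z and the coupling retains it, so the (E)-alkene is set by mechanism and not by an isomer ratio.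

**7 from 5 and 6.** The aryl-O–CH bond of the tether is cut. Forward, a Mitsunobu reaction of the chelated phenol of 5 with commercial lactamide 6 inverts the carbinol carbon to the required configuration.

**5 from 3 and 4; 3 from 1 and 2.** The O-allyl bond is cut to allyl bromide 4 and the ring A–C8 bond by a retro-Friedel–Crafts acylation to resorcinol 1 and arylacetic acid 2. One step assembles ring A, ring B and the C8–C7 unit from two bulk chemicals. The resulting ketone also differentiates the two phenols of 3 through its hydrogen bond.

## Alternatives that were turned down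

**Alternative 1:** the textbook disconnection of the C4–C8 bond.
- Forward key step: 1,2-addition of alkenyllithium A2 to the C4 carbonyl of 2-allyl-5-methoxy-1,4-benzoquinone A1 to give p-quinol A3, then O-methylation.
- It is short and regiochemically reasonable, since the other carbonyl is deactivated as a vinylogous ester.
- It was turned down because the quinone is flat and its C4 carbonyl faces are enantiotopic; neither partner carries a controlling element, and there is no dependable catalytic asymmetric alkenylation of a quinone carbonyl. A3 would be racemic and half of a late intermediate would be lost in a resolution.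
- Electron transfer from the organolithium to the quinone is a further loss channel.

**Alternative 2:** disconnection of the C4–OCH3 bond without a tether.
- Forward key step: oxidative dearomatisation of the free phenol A4 in methanol with PhI(OAc)2 or a chiral aryl iodide catalyst.
- It was turned down on mechanism. The oxidised ring A is a vinylogous quinone methide whose positive charge is shared with C7, where ring B stabilises it. Free methanol has no geometric reason to prefer the hindered C4 and should add at C7 to give quinone methide A5.
- Even if C4 were attacked, the chiral iodine centre sits on the C1 oxygen, para to and remote from C4, so face control of an external nucleophile would be weak.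

**Alternative 3:** disconnection of the C5–C6 bond, building ring A last.
- Forward key step: Dieckmann-type cyclisation of the acyclic (Z)-enone keto ester A6, whose tertiary ether stereocenter would be set earlier by asymmetric alkenylation of an α-keto ester. This gives vinylogous acid A7, which is then O-methylated.
- It was turned down for three reasons:
  - the (Z)-enone must be made and kept;
  - A7 is an unsymmetrical cyclic 1,3-dione that can be methylated on either oxygen, one giving 18 and the other the linearly conjugated 2,4-dienone isomer;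
  - the route needs well over a dozen steps to reach a ring that resorcinol supplies for nothing.

Key step: step 7

Remark on the chemistry: the sense of induction in step 7 follows from the enantiomer of 6, which is chosen to lead to 18.

## Route

Step 1
Reactants: 1 resorcinol; 2 (3,4-dimethoxyphenyl)acetic acid
Product: 3 1-(2,4-dihydroxyphenyl)-2-(3,4-dimethoxyphenyl)ethan-1-one
Conditions: BF3·OEt2 (solvent), 85 °C; then aq NaOAc
Reagents that add atoms: none
Why: Friedel–Crafts acylation of resorcinol by the BF3-activated acid occurs para to one hydroxyl and ortho to the other and stops at the chelated, deactivated mono-ketone; it joins ring A, ring B and the C8–C7 unit in one operation.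

Step 2
Reactants: 3 1-(2,4-dihydroxyphenyl)-2-(3,4-dimethoxyphenyl)ethan-1-one; 4 allyl bromide
Product: 5 1-[4-(allyloxy)-2-hydroxyphenyl]-2-(3,4-dimethoxyphenyl)ethan-1-one
Conditions: K2CO3 (1.1 equiv), acetone, reflux
Reagents that add atoms: none
Why: Williamson etherification; the hydroxyl ortho to the ketone is held in a hydrogen bond and is less acidic, so the weak base alkylates only the para hydroxyl, and the benzylic CH2 is not deprotonated by carbonate.

Step 3
Reactants: 5 1-[4-(allyloxy)-2-hydroxyphenyl]-2-(3,4-dimethoxyphenyl)ethan-1-one; 6 2-hydroxy-N,N-dimethylpropanamide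
Product: 7 2-{5-(allyloxy)-2-[(3,4-dimethoxyphenyl)acetyl]phenoxy}-N,N-dimethylpropanamide
Conditions: PPh3, diisopropyl azodicarboxylate (DIAD), THF, 0 °C → rt
Reagents that add atoms: none
Why: Mitsunobu reaction; the remaining phenol is acidic enough to act as pronucleophile and displaces the activated secondary hydroxyl of 6 by SN2 with inversion; the ketone CH2 is too weakly acidic to compete.

Step 4
Reactants: 7 2-{5-(allyloxy)-2-[(3,4-dimethoxyphenyl)acetyl]phenoxy}-N,N-dimethylpropanamide
Product: 9 (Z)-1-{4-(allyloxy)-2-[(1-(dimethylamino)-1-oxopropan-2-yl)oxy]phenyl}-2-(3,4-dimethoxyphenyl)ethenyl trifluoromethanesulfonate, via potassium Z-enolate 8 (not isolated)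
Conditions: KN(SiMe3)2 (1.05 equiv), THF, −78 °C; then PhNTf2, −78 → 0 °C
Reagents that add atoms: N-phenyl-bis(trifluoromethanesulfonimide), O=S(=O)(N(c1ccccc1)S(=O)(=O)C(F)(F)F)C(F)(F)F; KN(SiMe3)2, C[Si](C)(C)N([K])[Si](C)(C)C (supplies only the potassium of 8)
Why: The doubly activated ketone CH2 is far more acidic than the amide α-H, so one equivalent of base leaves the auxiliary stereocenter alone and gives the Z-enolate general for aryl benzyl ketones (enolate oxygen cis to ring B, aryl rings trans); O-sulfonylation fixes this geometry.

Step 5
Reactants: 9 (Z)-1-{4-(allyloxy)-2-[(1-(dimethylamino)-1-oxopropan-2-yl)oxy]phenyl}-2-(3,4-dimethoxyphenyl)ethenyl trifluoromethanesulfonate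
Product: 10 2-{5-(allyloxy)-2-[(E)-1-(3,4-dimethoxyphenyl)prop-1-en-2-yl]phenoxy}-N,N-dimethylpropanamide
Conditions: MeMgBr (1.3 equiv), Fe(acac)3 (5 mol %), THF/NMP, −30 °C
Reagents that add atoms: methylmagnesium bromide, C[Mg]Br
Why: Iron-catalysed Kumada-type coupling of an alkenyl triflate proceeds with retention, so CH3 takes the place of OTf and the (Z)-triflate becomes the (E)-alkene with ring A trans to ring B; at −30 °C the tertiary amide and the aryl allyl ether should survive, and zerovalent palladium, which would ionise the allyl ether, is avoided.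

Step 6
Reactants: 10 2-{5-(allyloxy)-2-[(E)-1-(3,4-dimethoxyphenyl)prop-1-en-2-yl]phenoxy}-N,N-dimethylpropanamide
Product: 12 2-{4-allyl-2-[(E)-1-(3,4-dimethoxyphenyl)prop-1-en-2-yl]-5-hydroxyphenoxy}-N,N-dimethylpropanamide, via ortho-dienone 11 (not isolated)
Conditions: 1,2-dichlorobenzene, 190 °C, sealed tube, argon
Reagents that add atoms: none
Why: Aromatic Claisen rearrangement ([3,3] shift, then tautomerisation of 11); the ortho position between the two oxygens is shielded by the branched lactamide ether, which the neighbouring alkenyl group pushes toward it, and a meta alkoxy donor directs migration para to itself, so the allyl group should go to the carbon that becomes C2; the neutral medium protects the auxiliary stereocenter and the olefin geometry.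

Step 7
Reactants: 12 2-{4-allyl-2-[(E)-1-(3,4-dimethoxyphenyl)prop-1-en-2-yl]-5-hydroxyphenoxy}-N,N-dimethylpropanamide
Product: 15 (8aS)-7-allyl-8a-[(E)-1-(3,4-dimethoxyphenyl)prop-1-en-2-yl]-3-methyl-3H-benzo[b][1,4]dioxine-2,6(8aH)-dione, via aryloxyiodane 13 (not isolated), via iminium ether 14 (not isolated)
Conditions: PhI(OCOCF3)2 (1.1 equiv), CH2Cl2, −40 → 0 °C; then H2O, 0 °C → rt; aq NaHCO3 work-up
Reagents that add atoms: water, O; [bis(trifluoroacetoxy)iodo]benzene, O=C(OI(c1ccccc1)OC(=O)C(F)(F)F)C(F)(F)F (supplies only the iodine ligands of 13 and the counter-ion of 14)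
Why: The phenol oxygen of 12 exchanges a trifluoroacetate ligand on PhI(OCOCF3)2 to give 13, whose collapse with loss of PhI turns ring A into a phenoxonium-type electrophile with its positive charge centred at C4, para to the former hydroxyl. The amide carbonyl oxygen of the tether on the C5 oxygen, the most nucleophilic group within reach, captures C4 to give iminium ether 14; water then adds to the iminium carbon and, in the acidic medium, expels dimethylamine to leave lactone 15. The closest known reaction type is the hypervalent-iodine dearomatisation of 4-alkylresorcinol mono-ethers that carry a lactic amide on the oxygen next to the alkyl group, which closes the same dioxanone at the alkyl-bearing carbon. The ring closed is the six-membered 1,4-dioxan-2-one (C4, C5, ether O, the lactate CH, the carbonyl C, acyloxy O), formed by 6-exo capture of the cationic C4 with C4 and C5 shared with ring A. The new stereocenter C4 is controlled by the lactate stereocenter: in the boat-like closure the two carbons face each other across the forming ring, the lactate CH3 sterically disfavours closure on one face of ring A, and the lactate enantiomer is chosen so that oxygen arrives on the face that makes C4 (S). Regioselectivity needs C4 to win over C7, over the ortho carbon C6 and over external nucleophiles: the tether can reach C7 only through an eight-membered ring, C6 carries less positive charge than the donor-substituted para carbon, and the medium holds no nucleophile better than trifluoroacetate. Chemoselectivity rests on the phenol being the only group that binds to iodine, so the styrene, the allyl group and ring B should be spared at low temperature. The minor C4 epimer is a diastereomer of 15 and is removed by chromatography, so the enantiomeric purity of 18 is fixed here.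

Step 8
Reactants: 15 (8aS)-7-allyl-8a-[(E)-1-(3,4-dimethoxyphenyl)prop-1-en-2-yl]-3-methyl-3H-benzo[b][1,4]dioxine-2,6(8aH)-dione
Product: 17 (S)-2-allyl-4-[(E)-1-(3,4-dimethoxyphenyl)prop-1-en-2-yl]-4-hydroxy-5-methoxycyclohexa-2,5-dien-1-one, via hydroxy ester 16 (not isolated)
Conditions: NaOMe (0.3 equiv), MeOH, 0 → 40 °C; then NH4Cl
Reagents that add atoms: methanol, CO
Why: Base-catalysed transesterification opens the α-alkoxy-activated lactone at the acyl carbon, leaving the C4–O bond and the configuration of C4 untouched, to give 16; methoxide then exchanges the vinylogous ester at C5 by conjugate addition–elimination, the lactate alkoxide being the better leaving group, so the auxiliary leaves as methyl lactate.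

Step 9
Reactants: 17 (S)-2-allyl-4-[(E)-1-(3,4-dimethoxyphenyl)prop-1-en-2-yl]-4-hydroxy-5-methoxycyclohexa-2,5-dien-1-one
Product: 18 (S)-2-allyl-4-[(E)-1-(3,4-dimethoxyphenyl)prop-1-en-2-yl]-4,5-dimethoxycyclohexa-2,5-dien-1-one
Conditions: NaH, MeI, THF/DMF, 0 °C → rt
Reagents that add atoms: iodomethane, CI
Why: Williamson O-methylation of the tertiary alkoxide; ring A has no acidic C–H (C4 is quaternary, C6–H is the α-carbon of a vinylogous ester) and the C4–O bond is not broken, so the (S) configuration is kept.

## Compound list

1 | resorcinol (benzene-1,3-diol) | Oc1cccc(O)c1 | starting material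
2 | (3,4-dimethoxyphenyl)acetic acid | COc1ccc(CC(=O)O)cc1OC | starting material
3 | 1-(2,4-dihydroxyphenyl)-2-(3,4-dimethoxyphenyl)ethan-1-one | COc1ccc(CC(=O)c2ccc(O)cc2O)cc1OC | intermediate
4 | allyl bromide (3-bromoprop-1-ene) | C=CCBr | starting material
5 | 1-[4-(allyloxy)-2-hydroxyphenyl]-2-(3,4-dimethoxyphenyl)ethan-1-one | COc1ccc(CC(=O)c2ccc(OCC=C)cc2O)cc1OC | intermediate
6 | 2-hydroxy-N,N-dimethylpropanamide (N,N-dimethyllactamide, one enantiomer; lactate stereochemistry not shown here or below) | CC(O)C(=O)N(C)C | starting material
7 | 2-{5-(allyloxy)-2-[(3,4-dimethoxyphenyl)acetyl]phenoxy}-N,N-dimethylpropanamide | COc1ccc(CC(=O)c2ccc(OCC=C)cc2OC(C)C(=O)N(C)C)cc1OC | intermediate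
8 | potassium (Z)-enolate of 7 (enolate oxygen cis to ring B) | [K+].[O-]/C(=C\c1ccc(OC)c(OC)c1)c1ccc(OCC=C)cc1OC(C)C(=O)N(C)C | intermediate (not isolated)
9 | (Z)-1-{4-(allyloxy)-2-[(1-(dimethylamino)-1-oxopropan-2-yl)oxy]phenyl}-2-(3,4-dimethoxyphenyl)ethenyl trifluoromethanesulfonate | O=S(=O)(O/C(=C\c1ccc(OC)c(OC)c1)c1ccc(OCC=C)cc1OC(C)C(=O)N(C)C)C(F)(F)F | intermediate
10 | 2-{5-(allyloxy)-2-[(E)-1-(3,4-dimethoxyphenyl)prop-1-en-2-yl]phenoxy}-N,N-dimethylpropanamide | C/C(=C\c1ccc(OC)c(OC)c1)c1ccc(OCC=C)cc1OC(C)C(=O)N(C)C | intermediate
11 | 6-allyl-4-[(E)-1-(3,4-dimethoxyphenyl)prop-1-en-2-yl]-3-{[1-(dimethylamino)-1-oxopropan-2-yl]oxy}cyclohexa-2,4-dien-1-one (both C6 epimers) | C=CCC1C=C(/C(C)=C/c2ccc(OC)c(OC)c2)C(OC(C)C(=O)N(C)C)=CC1=O | intermediate (not isolated)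
12 | 2-{4-allyl-2-[(E)-1-(3,4-dimethoxyphenyl)prop-1-en-2-yl]-5-hydroxyphenoxy}-N,N-dimethylpropanamide | C=CCc1cc(/C(C)=C/c2ccc(OC)c(OC)c2)c(OC(C)C(=O)N(C)C)cc1O | intermediate
13 | {2-allyl-4-[(E)-1-(3,4-dimethoxyphenyl)prop-1-en-2-yl]-5-[(1-(dimethylamino)-1-oxopropan-2-yl)oxy]phenoxy}(phenyl)-λ3-iodanyl trifluoroacetate | C=CCc1cc(/C(C)=C/c2ccc(OC)c(OC)c2)c(OC(C)C(=O)N(C)C)cc1OI(c3ccccc3)OC(=O)C(F)(F)F | intermediate (not isolated)
14 | (8aS)-7-allyl-8a-[(E)-1-(3,4-dimethoxyphenyl)prop-1-en-2-yl]-N,N,3-trimethyl-6-oxo-3,6-dihydro-8aH-benzo[b][1,4]dioxin-2-iminium trifluoroacetate | C=CCC1=C[C@@]2(/C(C)=C/c3ccc(OC)c(OC)c3)OC(=[N+](C)C)C(C)OC2=CC1=O.[O-]C(=O)C(F)(F)F | intermediate (not isolated)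
15 | (8aS)-7-allyl-8a-[(E)-1-(3,4-dimethoxyphenyl)prop-1-en-2-yl]-3-methyl-3H-benzo[b][1,4]dioxine-2,6(8aH)-dione (dioxanone fused to ring A through C4 and C5) | C=CCC1=C[C@@]2(/C(C)=C/c3ccc(OC)c(OC)c3)OC(=O)C(C)OC2=CC1=O | intermediate
16 | methyl 2-{[(6S)-4-allyl-6-[(E)-1-(3,4-dimethoxyphenyl)prop-1-en-2-yl]-6-hydroxy-3-oxocyclohexa-1,4-dien-1-yl]oxy}propanoate | C=CCC1=C[C@](O)(/C(C)=C/c2ccc(OC)c(OC)c2)C(OC(C)C(=O)OC)=CC1=O | intermediate (not isolated)
17 | (S)-2-allyl-4-[(E)-1-(3,4-dimethoxyphenyl)prop-1-en-2-yl]-4-hydroxy-5-methoxycyclohexa-2,5-dien-1-one | C=CCC1=C[C@](O)(/C(C)=C/c2ccc(OC)c(OC)c2)C(OC)=CC1=O | intermediate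
18 | (S)-2-allyl-4-[(E)-1-(3,4-dimethoxyphenyl)prop-1-en-2-yl]-4,5-dimethoxycyclohexa-2,5-dien-1-one | C=CCC1=C[C@](OC)(/C(C)=C/c2ccc(OC)c(OC)c2)C(OC)=CC1=O | target

## Step count and least certain steps

Total step count: 9. Longest linear sequence: 9 steps (from 1 and 2; compounds 4 and 6 enter as purchased reagents).

**Step 7 (key step).**
- Most likely failures:
  - capture of the delocalised cation at C7 or at the ortho carbon C6 instead of C4;
  - direct oxidation of the electron-rich styrene or of ring B by the iodine reagent;
  - insufficient facial selectivity, if the lactate methyl group does not discriminate strongly enough between the two faces at C4;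
  - hydrolysis of the iminium ether with loss of the ring oxygen instead of the amine.
- All of these stem from oxidising a phenol that is conjugated with a donor-substituted alkene.
- Fallback: form the C4–C8 bond by polar addition to a quinone and separate the enantiomers. It sets out from allyl bromide 4 and returns at 17.
  - Commercial 3-methoxyphenol is allylated with 4 (K2CO3, acetone) to 1-(allyloxy)-3-methoxybenzene F1.
  - Claisen rearrangement (N,N-diethylaniline, 190 °C) gives 2-allyl-5-methoxyphenol F2 after removal of the regioisomer.
  - Oxidation with (KSO3)2NO in buffered aqueous acetone gives 2-allyl-5-methoxy-1,4-benzoquinone F3.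
  - Separately, commercial 4-iodo-1,2-dimethoxybenzene and propyne (Pd(PPh3)2Cl2, CuI, Et3N) give 1,2-dimethoxy-4-(prop-1-yn-1-yl)benzene F4.
  - Hydrozirconation with Cp2Zr(H)Cl and iodinolysis give (E)-4-(2-iodoprop-1-en-1-yl)-1,2-dimethoxybenzene F5.
  - Iodine–lithium exchange (t-BuLi, Et2O, −78 °C) and addition to F3 at the carbonyl that is not deactivated as a vinylogous ester give the racemic p-quinol F6.
  - F6 is resolved by preparative chromatography on a chiral stationary phase to give 17, and the route resumes at step 9.

**Step 6.**
- Most likely failures: migration of the allyl group into the position between the two oxygens, and thermal erosion of the auxiliary stereocenter.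
- Fallback: replace the sigmatropic shift by halogenation and cross-coupling. It sets out from 10 and returns at 12.
  - Deallylation with Pd(PPh3)4 and morpholine gives 2-{2-[(E)-1-(3,4-dimethoxyphenyl)prop-1-en-2-yl]-5-hydroxyphenoxy}-N,N-dimethylpropanamide F7.
  - N-iodosuccinimide in MeCN at −20 °C iodinates the activated position ortho to the hydroxyl and para to the ether to give 2-{2-[(E)-1-(3,4-dimethoxyphenyl)prop-1-en-2-yl]-5-hydroxy-4-iodophenoxy}-N,N-dimethylpropanamide F8.
  - Stille coupling with allyltributylstannane (Pd(PPh3)4, DMF, 80 °C) gives 12.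

**Step 5 (with the geometry set in step 4).**
- Most likely failures: incomplete Z-selectivity of enolisation carried through as an E/Z mixture, reduction or homocoupling of the triflate, and attack of MeMgBr on the amide or the allyl ether.
- Fallback: make the C8–C9 bond by carbonyl addition and the alkene by elimination. It sets out from 7 and returns at 10, bypassing steps 4 and 5.
  - MeCeCl2 (from MeLi and CeCl3, THF, −78 °C), chosen to suppress enolisation, gives 2-{5-(allyloxy)-2-[1-(3,4-dimethoxyphenyl)-2-hydroxypropan-2-yl]phenoxy}-N,N-dimethylpropanamide F9.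
  - Dehydration under equilibrating acid (catalytic p-TsOH, toluene, 60 °C) should favour the conjugated (E)-alkene 10, which is purified from its isomers.

**Step 3.**
- Most likely failures: sluggish reaction of the hydrogen-bonded, hindered phenol, with elimination or partial racemisation of the activated lactamide.
- Fallback: alkylate with a preformed electrophile. It sets out from 6 and 5 and returns at 7.
  - 6 is converted (Tf2O, 2,6-lutidine, CH2Cl2, −78 °C) into 1-(dimethylamino)-1-oxopropan-2-yl trifluoromethanesulfonate F10.
  - The potassium phenoxide of 5 (K2CO3, MeCN, 0 °C → rt) displaces the triflate with inversion to give 7.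

**Step 8.**
- Most likely failures: slow exchange at the hindered C5, so that the reaction stops at the ring-opened ester, and reversible conjugate addition of methoxide to C3 of the free p-quinol.
- Fallback: methylate before the exchange and run the exchange under acid. It sets out from 15 and returns at 18, bypassing 17 and step 9.
  - K2CO3 (catalytic) in MeOH at −20 °C stops at hydroxy ester 16, which is isolated in this variant.
  - NaH and MeI give methyl 2-{[(6S)-4-allyl-6-[(E)-1-(3,4-dimethoxyphenyl)prop-1-en-2-yl]-6-methoxy-3-oxocyclohexa-1,4-dien-1-yl]oxy}propanoate F11.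
  - Acid-catalysed exchange of the vinylogous ester (catalytic camphorsulfonic acid, MeOH, rt) then gives 18 directly.

## Further compounds

F1 | step 7 | 1-(allyloxy)-3-methoxybenzene | C=CCOc1cccc(OC)c1
F2 | step 7 | 2-allyl-5-methoxyphenol | C=CCc1ccc(OC)cc1O
F3 | step 7 | 2-allyl-5-methoxy-1,4-benzoquinone | C=CCC1=CC(=O)C(OC)=CC1=O
F4 | step 7 | 1,2-dimethoxy-4-(prop-1-yn-1-yl)benzene | CC#Cc1ccc(OC)c(OC)c1
F5 | step 7 | (E)-4-(2-iodoprop-1-en-1-yl)-1,2-dimethoxybenzene | C/C(I)=C\c1ccc(OC)c(OC)c1
F6 | step 7 | racemic 2-allyl-4-[(E)-1-(3,4-dimethoxyphenyl)prop-1-en-2-yl]-4-hydroxy-5-methoxycyclohexa-2,5-dien-1-one | C=CCC1=CC(O)(/C(C)=C/c2ccc(OC)c(OC)c2)C(OC)=CC1=O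
F7 | step 6 | 2-{2-[(E)-1-(3,4-dimethoxyphenyl)prop-1-en-2-yl]-5-hydroxyphenoxy}-N,N-dimethylpropanamide | C/C(=C\c1ccc(OC)c(OC)c1)c1ccc(O)cc1OC(C)C(=O)N(C)C
F8 | step 6 | 2-{2-[(E)-1-(3,4-dimethoxyphenyl)prop-1-en-2-yl]-5-hydroxy-4-iodophenoxy}-N,N-dimethylpropanamide | C/C(=C\c1ccc(OC)c(OC)c1)c1cc(I)c(O)cc1OC(C)C(=O)N(C)C
F9 | step 5 | 2-{5-(allyloxy)-2-[1-(3,4-dimethoxyphenyl)-2-hydroxypropan-2-yl]phenoxy}-N,N-dimethylpropanamide (both carbinol epimers) | COc1ccc(CC(C)(O)c2ccc(OCC=C)cc2OC(C)C(=O)N(C)C)cc1OC
F10 | step 3 | 1-(dimethylamino)-1-oxopropan-2-yl trifluoromethanesulfonate | CC(OS(=O)(=O)C(F)(F)F)C(=O)N(C)C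
F11 | step 8 | methyl 2-{[(6S)-4-allyl-6-[(E)-1-(3,4-dimethoxyphenyl)prop-1-en-2-yl]-6-methoxy-3-oxocyclohexa-1,4-dien-1-yl]oxy}propanoate | C=CCC1=C[C@](OC)(/C(C)=C/c2ccc(OC)c(OC)c2)C(OC(C)C(=O)OC)=CC1=O
A1 | alternative 1 | 2-allyl-5-methoxy-1,4-benzoquinone | C=CCC1=CC(=O)C(OC)=CC1=O
A2 | alternative 1 | (Z)-[1-(3,4-dimethoxyphenyl)prop-1-en-2-yl]lithium | [Li]/C(C)=C/c1ccc(OC)c(OC)c1
A3 | alternative 1 | racemic 2-allyl-4-[(E)-1-(3,4-dimethoxyphenyl)prop-1-en-2-yl]-4-hydroxy-5-methoxycyclohexa-2,5-dien-1-one | C=CCC1=CC(O)(/C(C)=C/c2ccc(OC)c(OC)c2)C(OC)=CC1=O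
A4 | alternative 2 | 2-allyl-4-[(E)-1-(3,4-dimethoxyphenyl)prop-1-en-2-yl]-5-methoxyphenol | C=CCc1cc(/C(C)=C/c2ccc(OC)c(OC)c2)c(OC)cc1O
A5 | alternative 2 | 2-allyl-4-[1-(3,4-dimethoxyphenyl)-1-methoxypropan-2-ylidene]-5-methoxycyclohexa-2,5-dien-1-one (quinone methide, geometry undefined) | C=CCC1=CC(=C(C)C(OC)c2ccc(OC)c(OC)c2)C(OC)=CC1=O
A6 | alternative 3 | methyl (2S,3Z)-4-acetyl-2-[(E)-1-(3,4-dimethoxyphenyl)prop-1-en-2-yl]-2-methoxyhepta-3,6-dienoate | C=CC/C(C(C)=O)=C/[C@](OC)(/C(C)=C/c1ccc(OC)c(OC)c1)C(=O)OC
A7 | alternative 3 | (S)-2-allyl-4-[(E)-1-(3,4-dimethoxyphenyl)prop-1-en-2-yl]-5-hydroxy-4-methoxycyclohexa-2,5-dien-1-one | C=CCC1=C[C@](OC)(/C(C)=C/c2ccc(OC)c(OC)c2)C(O)=CC1=O
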